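## Structural features

- Read from the SMILES as (1S,2S,3R,6R), the target is a 7-oxabicyclo[4.1.0]hept-4-ene. It has one cyclohexene ring (C1–C6, C4=C5) cis-fused across C1–C6 to an oxirane, and one exocyclic carbon, C7 (CH2OBz), on C1.
- The four stereocentres form an unbroken, fully oxygenated row C6–C1–C2–C3. C1 is fully substituted (O, C2, C6, C7).
- The oxirane oxygen is cis to the free hydroxyl on C2 and trans to the benzoate on C3.
- Both alkene termini are flanked by C–O bonds: C5 by the oxirane carbon C6, and C4 by the benzoate carbon C3. The molecule is therefore a vinyl oxirane and an allylic ester at once: acid, soft nucleophiles and low-valent metals open it, loss of its oxygen functions leads downhill to an arene, and base lets benzoyl groups move between O3 and O2.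
- The real difficulty is the quaternary C1–O centre, held between two oxygenated stereocentres in the right sense to both, together with the exact placing of the double bond.
- The key step exploits the string C7–C1–C6–C5=C4. With C7 raised to the acid level this is a γ,δ-unsaturated acid, the retron of a Claisen rearrangement.
- C4 is tied back to C1 through C3 and C2. The retro-[3,3] step (C1–C6 cut, carboxyl oxygen joined to C4) therefore gives no chain but the six-membered ring O–C7–C1–C2–C3–C4, an aldono-1,5-lactone. In it C7, C1, C2, C3, C4 and C5 are C1′ to C6′ of D-glucose, and the trans C2/C3 diol has the D-gluco C3′/C4′ configuration.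

## Logic of the disconnections

**13 back to 11 (through 12).**
- Cut: the two acyl–oxygen bonds at O7 and O3.
- Reason: the benzoates are the groups least able to survive enolate, hydride and fluoride chemistry, and they migrate under base.
- Gain: no ester has to be carried or exchanged, and one kind of protecting group serves the whole route.
- Demand: the last step must acylate the primary O7 and the allylic O3 but leave the hindered O2 free.

**11 back to 9 (through 10).**
- Cut: the oxirane bond C6–O; the free hydroxyls become silyl ethers.
- Reason: the oxirane oxygen already sits on C1, so C6 needs only a leaving group on the opposite face.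
- Gain: the fragile vinyl oxirane is replaced by an allylic chloride and silyl ethers that tolerate heat, hydride and chromatography.
- Demand: chlorine must stand trans to the C1 oxygen, and the 3-exo closure must outrun every other reaction of the released alkoxides.

**9 back to 7 (through 8).**
- No skeletal bond is cut; C7 is raised from the alcohol to the acid level.
- Reason: this exposes the γ,δ-unsaturated acid retron C7–C1–C6–C5=C4.
- Gain: none in size, but it opens the key disconnection.
- Demand: the forward reduction must spare the allylic chloride.

**7 back to 4 (through 6 and 5), the key disconnection.**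
- Cut: C1–C6. Joined: the carboxyl oxygen to C4. The double bond moves from C4=C5 to C5=C6.
- Reason: this is the only cut that removes the quaternary centre, the C6 stereocentre and the carbocycle together.
- Gain: a cyclohexene with four contiguous stereocentres falls back to a sugar lactone whose three stereocentres are bought, plus one alkene of defined geometry.
- Demand: a ketene acetal must form next to a β-silyloxy group. The rearrangement must then pass through a boat array, with the alkenyl group axial and the alkene E.

**4 back to 3.**
- Cut: the double bond C5=C6 (C6′=C7′).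
- Reason: C6 is the only carbon that the hexose lacks, and a one-carbon olefination can bring it in together with its leaving group.
- Gain: the substrate becomes a plain hexose derivative.
- Demand: high E selectivity under non-basic conditions, because C4 (C5′) is an epimerisable centre that carries all the stereochemical information for the key step.

**3 back to 2 and 1.**
- Cut: four O–Si bonds; C5 (C6′) returns to the alcohol level.
- Reason: the primary position can be told apart from the three secondary ones by reactivity alone.
- Gain: the commercial starting material 1 is reached.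
- Demand: oxidation at the primary silyl ether only, without loss of configuration at C5′.

## Other disconnections considered

Alternative 1: (the first that comes to mind)
- Cut: both C–O bonds of the oxirane.
- Forward key step: hydroxyl-directed epoxidation (vanadium/TBHP or a peracid) of the C1=C6 bond of the dienol A1, with the C2 hydroxyl delivering oxygen to its own face.
- The step forms only two C–O bonds. The ring, C2, C3 and the enantiopurity are all left inside A1.
- A1 is a trans-dihydrodiol ester of an arene, one elimination away from aromaticity. Neither the chiral pool nor a direct catalytic desymmetrisation offers an entry to it.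
- Microbial arene cis-dihydrodiols have the wrong relative configuration at C3. They would need an inversion on a diene that is prone to aromatise.
- The directing effect also has to beat the second double bond, and the acid-labile vinyl oxirane would be born in an acidic or Lewis-acidic medium.
- The difficulty is moved, not solved, so the chosen plan is preferred.

Alternative 2:
- Cut: C6–O, with a second oxygen inserted between the C1 oxygen and C4. This leads back to the endoperoxide A2.
- Forward key step: [4+2] addition of singlet oxygen to A1. A phosphine then removes one ring oxygen, and the C1 alkoxide collapses in the SN2′ sense onto C6.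
- This is a single-atom deletion on a ring type on which it is known, and it sets C1 in a cycloaddition. It nevertheless starts from the same fragile A1.
- Each face of this trans-disubstituted diene carries one substituent. Face selection therefore rests on a soft balance between steering by the hydroxyl and shielding by the benzoate.
- The phosphine has to attack the oxygen on C4 and not that on C1.
- The C3 benzoate stands anti to the activated C4–O bond and may take part.
- Step economy is no better, since A1 must still be made.

Alternative 3:
- Cut: C1–C6 and C6–O together.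
- Forward key step: deprotonation of the (Z)-allyl sulfonium salt A3, addition of the ylide carbon C6 to the ketone C1, and closure of the betaine to the protected vinyl oxirane A4.
- The bond set resembles that of the chosen plan, but stereocontrol is weaker. C1 would depend on 1,2-induction from C2 in a flexible chain.
- C6 would depend on reversible betaine formation, because only the anti betaine can close.
- The ylide carries the C3 oxygen in the vinylogous β-position, and the ketone is enolisable with the same oxygen at its β-carbon. Two elimination channels therefore compete.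
- The seven-carbon chain, the Z alkene and differentiated protecting groups would have to be built stepwise, which makes the route longer.
- In the chosen plan the tether enforces the face of attack and the chain is bought.

Key step: step 4

Remark on numbering: unprimed locants C1–C7 are those of the target. Primed locants are sugar positions, with C1′→C7, C2′→C1, C3′→C2, C4′→C3, C5′→C4, C6′→C5 and C7′→C6. TES = triethylsilyl.

## Route

Step 1
Reactants: 1 D-glucono-1,5-lactone
Product: 2 2,3,4,6-tetrakis-O-(triethylsilyl)-D-glucono-1,5-lactone
Conditions: TESCl (5 equiv), imidazole, cat. DMAP, DMF, 0 °C to rt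
Reagents that add atoms: chlorotriethylsilane, CC[Si](Cl)(CC)CC
Why: Exhaustive silyl ether formation under mild base; fast silylation in an aprotic medium should fix the six-membered lactone before it can isomerise to the 1,4-lactone. No stereocentre is touched, and one kind of group protects all four oxygens.

Step 2
Reactants: 2 2,3,4,6-tetrakis-O-(triethylsilyl)-D-glucono-1,5-lactone
Product: 3 2,3,4-tris-O-(triethylsilyl)-D-gluco-hexodialdono-1,5-lactone (aldehyde at C6′)
Conditions: (COCl)2, DMSO, CH2Cl2, −78 to −35 °C; then Et3N, −78 to −20 °C
Reagents that add atoms: none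
Why: Swern oxidation applied directly to a silyl ether: the chlorosulfonium salt attacks only the unhindered primary TES ether, turns it into the alkoxysulfonium ion and so into the aldehyde, while the three secondary TES ethers stay. Adding the amine cold and working up early should keep C5′ intact; epimerisation at C2′ would be harmless because that centre becomes planar in step 4.

Step 3
Reactants: 3 2,3,4-tris-O-(triethylsilyl)-D-gluco-hexodialdono-1,5-lactone
Product: 4 (E)-7-chloro-6,7-dideoxy-2,3,4-tris-O-(triethylsilyl)-D-gluco-hept-6-enono-1,5-lactone
Conditions: CrCl2 (6–8 equiv), CHCl3, THF, 65 °C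
Reagents that add atoms: chloroform, ClC(Cl)Cl
Why: Takai olefination: the geminal dichromium reagent adds to the aldehyde, and elimination from the less crowded β-oxido chromium species should give the E chloride. The medium is not basic, so C5′ is not enolised, and lactone and silyl ethers are inert to chromium(II).

Step 4
Reactants: 4 (E)-7-chloro-6,7-dideoxy-2,3,4-tris-O-(triethylsilyl)-D-gluco-hept-6-enono-1,5-lactone
Product: 7 (1R,2S,5R,6S)-2-chloro-1,5,6-tris(triethylsilyloxy)cyclohex-3-ene-1-carboxylic acid, via trimethylsilyl ketene acetal 5 (not isolated), via trimethylsilyl ester 6 (not isolated)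
Conditions: LiHMDS, TMSCl–Et3N (internal quench), THF, −78 °C; solvent change to PhMe, 100 °C; aq. citric acid, THF, rt
Reagents that add atoms: none
Why: LiHMDS removes H-2′ of 4 and the enolate is silylated on oxygen as it forms, which should give the cyclic ketene acetal 5 before the C3′ silyloxy group can leave in the E1cB sense. On heating, 5 undergoes a concerted suprafacial [3,3]-sigmatropic shift (Ireland–Claisen rearrangement in its alicyclic, lactone form; the closest relatives are the rearrangements of 6-alkenyl δ-lactone silyl ketene acetals to cyclohexenecarboxylic acids and of 2-vinyl-3,4-dihydro-2H-pyrans, glycal-derived ones included, to cyclohexenecarbaldehydes), in which C2′–C7′ (C1–C6) forms, C5′–O5′ (C4–O) breaks, C5′=C6′ (C4=C5) appears and the ring oxygen ends as the carbonyl oxygen of the silyl ester 6. The carbocycle is thus closed by ring transposition through a bicyclo[2.2.2]octadiene-like array and not by a Baldwin-type attack, and because the termini C2′ and C5′ are held by the two-atom bridge C3′–C4′, only the boat transition state with an axial alkenyl group is possible. At C1 the new bond can reach C2′ only on the face that carries the alkenyl group (the β face of the D-sugar), which places O2′ cis to O3′ (C2–O) and trans to O4′ (C3–O) on the new ring, while the C5′ stereocentre is consumed in the transfer. At C6 the E substituent of C7′ eclipses O2′ across the forming bond in the boat array and ends trans to it on the new ring, so that the (E)-chloride gives the anti chlorohydrin ether (6S in target numbering) that step 7 needs, whereas any Z isomer would suffer a syn contact between chlorine and O3′ and should react more slowly. The step needs O-silylation to outrun β-elimination and rearrangement to outrun ionisation or allylic shift of the product chloride; the internal quench at −78 °C serves the first, and the non-polar medium, the absence of Lewis acids and the rate gain of a ketene acetal, which keeps the temperature near 100 °C, serve the second. The three bulky, mutually trans silyl ethers destabilise the all-equatorial half-chair and so raise the share of the all-axial conformer from which the reaction starts, although the syn-axial contact between O3′ and the alkenyl group remains as a cost. Mild aqueous acid then cleaves only the silyl ester and gives 7.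

Step 5
Reactants: 7 (1R,2S,5R,6S)-2-chloro-1,5,6-tris(triethylsilyloxy)cyclohex-3-ene-1-carboxylic acid
Product: 8 methyl (1R,2S,5R,6S)-2-chloro-1,5,6-tris(triethylsilyloxy)cyclohex-3-ene-1-carboxylate
Conditions: TMSCHN2, PhMe–MeOH, 0 °C
Reagents that add atoms: (trimethylsilyl)diazomethane, C[Si](C)(C)C=[N+]=[N-]
Why: O-alkylation of the carboxylate by a diazoalkane takes place away from the crowded C1 and is therefore insensitive to hindrance; the medium is neutral. Prompt esterification also removes the carboxylate, the one internal nucleophile placed to attack the allylic chloride at C4 in the SN2′ sense.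

Step 6
Reactants: 8 methyl (1R,2S,5R,6S)-2-chloro-1,5,6-tris(triethylsilyloxy)cyclohex-3-ene-1-carboxylate
Product: 9 [(1S,2S,5R,6S)-2-chloro-1,5,6-tris(triethylsilyloxy)cyclohex-3-en-1-yl]methanol
Conditions: DIBAL-H (3 equiv), CH2Cl2, −78 to −20 °C; aq. Rochelle salt
Reagents that add atoms: none
Why: Ester reduction with an electrophilic aluminium hydride, which at low temperature leaves the allylic chloride and the silyl ethers alone, whereas a nucleophilic hydride could displace chloride. The C7 oxygen lies on the same face as chlorine and cannot displace it; no stereocentre changes (the descriptor at C1 changes only through priorities).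

Step 7
Reactants: 9 [(1S,2S,5R,6S)-2-chloro-1,5,6-tris(triethylsilyloxy)cyclohex-3-en-1-yl]methanol
Product: 11 (1S,2S,3R,6R)-1-(hydroxymethyl)-7-oxabicyclo[4.1.0]hept-4-ene-2,3-diol, via chlorohydrin tetraol 10 (not isolated)
Conditions: TBAF (3.5 equiv), THF, 0 °C to rt
Reagents that add atoms: none
Why: Fluoride desilylation frees the C1 alkoxide anti to the C6–Cl bond, and an intramolecular Williamson closure (3-exo-tet, inversion at C6) should give the cis-fused oxirane on the face of the C1 oxygen, hence cis to C2–OH. The oxygens on C2 and C7 cannot reach the rear side of C6, and C2–O is cis to the new oxirane and so cannot open it at C1.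

Step 8
Reactants: 11 (1S,2S,3R,6R)-1-(hydroxymethyl)-7-oxabicyclo[4.1.0]hept-4-ene-2,3-diol
Product: 13 [(1S,2S,3R,6R)-3-(benzoyloxy)-2-hydroxy-7-oxabicyclo[4.1.0]hept-4-en-1-yl]methyl benzoate, via primary monobenzoate 12 (not isolated)
Conditions: BzCl (2.1 equiv), pyridine, CH2Cl2, −40 to −10 °C
Reagents that add atoms: benzoyl chloride, O=C(Cl)c1ccccc1
Why: Sterically controlled acylation: the primary O7 should react first, then the allylic O3, which has the flat C4 as neighbour. O2 lies between the fully substituted C1 (now bearing CH2OBz) and C3 and is hydrogen-bonded to the cis oxirane oxygen, so it should remain free; excess pyridine keeps the vinyl oxirane away from acid.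

## Compound list

1 | D-glucono-1,5-lactone | O=C1[C@H](O)[C@@H](O)[C@H](O)[C@@H](CO)O1 | starting material
2 | 2,3,4,6-tetrakis-O-(triethylsilyl)-D-glucono-1,5-lactone | O=C1[C@H](O[Si](CC)(CC)CC)[C@@H](O[Si](CC)(CC)CC)[C@H](O[Si](CC)(CC)CC)[C@@H](CO[Si](CC)(CC)CC)O1 | intermediate
3 | 2,3,4-tris-O-(triethylsilyl)-D-gluco-hexodialdono-1,5-lactone | O=C1[C@H](O[Si](CC)(CC)CC)[C@@H](O[Si](CC)(CC)CC)[C@H](O[Si](CC)(CC)CC)[C@@H](C=O)O1 | intermediate
4 | (E)-7-chloro-6,7-dideoxy-2,3,4-tris-O-(triethylsilyl)-D-gluco-hept-6-enono-1,5-lactone | O=C1[C@H](O[Si](CC)(CC)CC)[C@@H](O[Si](CC)(CC)CC)[C@H](O[Si](CC)(CC)CC)[C@@H](/C=C/Cl)O1 | intermediate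
5 | cyclic trimethylsilyl ketene acetal of 4 (C1′=C2′ enol form, O1′-SiMe3) | C[Si](C)(C)OC1=C(O[Si](CC)(CC)CC)[C@@H](O[Si](CC)(CC)CC)[C@H](O[Si](CC)(CC)CC)[C@@H](/C=C/Cl)O1 | intermediate
6 | trimethylsilyl (1R,2S,5R,6S)-2-chloro-1,5,6-tris(triethylsilyloxy)cyclohex-3-ene-1-carboxylate | C[Si](C)(C)OC(=O)[C@@]1(O[Si](CC)(CC)CC)[C@@H](Cl)C=C[C@@H](O[Si](CC)(CC)CC)[C@@H]1O[Si](CC)(CC)CC | intermediate
7 | (1R,2S,5R,6S)-2-chloro-1,5,6-tris(triethylsilyloxy)cyclohex-3-ene-1-carboxylic acid | OC(=O)[C@@]1(O[Si](CC)(CC)CC)[C@@H](Cl)C=C[C@@H](O[Si](CC)(CC)CC)[C@@H]1O[Si](CC)(CC)CC | intermediate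
8 | methyl (1R,2S,5R,6S)-2-chloro-1,5,6-tris(triethylsilyloxy)cyclohex-3-ene-1-carboxylate | COC(=O)[C@@]1(O[Si](CC)(CC)CC)[C@@H](Cl)C=C[C@@H](O[Si](CC)(CC)CC)[C@@H]1O[Si](CC)(CC)CC | intermediate
9 | [(1S,2S,5R,6S)-2-chloro-1,5,6-tris(triethylsilyloxy)cyclohex-3-en-1-yl]methanol | OC[C@@]1(O[Si](CC)(CC)CC)[C@@H](Cl)C=C[C@@H](O[Si](CC)(CC)CC)[C@@H]1O[Si](CC)(CC)CC | intermediate
10 | (1S,2S,3R,6S)-6-chloro-1-(hydroxymethyl)cyclohex-4-ene-1,2,3-triol | OC[C@@]1(O)[C@@H](Cl)C=C[C@@H](O)[C@@H]1O | intermediate
11 | (1S,2S,3R,6R)-1-(hydroxymethyl)-7-oxabicyclo[4.1.0]hept-4-ene-2,3-diol | OC[C@@]12O[C@@H]1C=C[C@@H](O)[C@@H]2O | intermediate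
12 | [(1S,2S,3R,6R)-2,3-dihydroxy-7-oxabicyclo[4.1.0]hept-4-en-1-yl]methyl benzoate | O=C(OC[C@@]12O[C@@H]1C=C[C@@H](O)[C@@H]2O)c1ccccc1 | intermediate
13 | [(1S,2S,3R,6R)-3-(benzoyloxy)-2-hydroxy-7-oxabicyclo[4.1.0]hept-4-en-1-yl]methyl benzoate | O=C(OC[C@@]12O[C@@H]1C=C[C@@H](OC(=O)c1ccccc1)[C@@H]2O)c1ccccc1 | target

## Step count and least certain steps

Total step count: 8. Longest linear sequence: 8 steps (1 to 13; the route is fully linear).

Origin of the stereocentres:
- C2 and C3 come from C3′ and C4′ of 1 and are never touched.
- C1 is set in step 4.
- C6 is set in step 4 and inverted by design in step 7.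

**Step 4 (key step).**
- Most likely failure: β-elimination of the C3′ silyloxy group from the lactone enolate before it is silylated, because the enolate of an aldonolactone has a leaving group at its β-carbon.
- Second: a high barrier of the crowded boat array (O2′ eclipsed with chlorine, O3′ syn-axial to the alkenyl group). This would call for temperatures at which the allylic chloride shifts or ionises.
- Fallback (from 4, back at 9): the enolate is avoided altogether. DIBAL-H at −78 °C reduces 4 to the lactol F1. Mesylation in the presence of DBU eliminates across C1′–C2′ (axial leaving group anti to the axial H-2′) to the 2-silyloxy glycal F2, a neutral allyl vinyl ether with the same tether. Heating in base-washed glass (o-dichlorobenzene, sealed tube) should lead through the same boat array to the aldehyde F3. NaBH4 reduces this to 9, so steps 5 and 6 fall away.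

**Step 2.**
- Most likely failure: loss of configuration at C5′, or β-elimination of the C4′ silyloxy group, once the amine meets the α-acyloxy aldehyde. Partial cleavage of secondary silyl ethers by adventitious HCl during the warm phase is also possible.
- Fallback (from 2, back at 3): deprotection and oxidation are separated, and no base is used. Aqueous acetic acid in THF at 0 °C removes only the primary silyl group and gives the primary alcohol F4. Dess–Martin periodinane buffered with NaHCO3 then oxidises this to 3.

**Step 3.**
- Most likely failure: chloroform is slow to form the dichromium reagent and needs heat. During that time the sensitive aldehyde may epimerise, eliminate or be reduced at the C5′–O bond, and the geometric purity may suffer.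
- Fallback (from 3, back at 4): carbon and halogen are introduced in two mild operations. A Takai-type stannyl olefination (Bu3SnCHBr2, CrCl2, LiI, THF–DMF, rt) gives the (E)-vinylstannane F5. Chlorodestannylation with CuCl2 in THF at rt, which retains the geometry, gives 4.

**Step 7.**
- Most likely failure: migration of the oxirane toward the C7 alkoxide (Payne-type equilibration) in the strongly basic fluoride medium, and loss of the water-soluble triol while the ammonium salts are removed.
- Fallback (from 9, back at 13, bypassing 10 to 12): the C7 oxygen is capped first and the silyl groups are removed under acid. Benzoylation of 9 (BzCl, pyridine, DMAP) gives the primary benzoate F6. HF·pyridine in THF–pyridine gives the chlorohydrin triol F7, which cannot rearrange. One equivalent of BzCl with collidine at −40 °C acylates the allylic O3 to the dibenzoate chlorohydrin F8 (the tertiary C1–OH is inert). DBU in CH2Cl2 at 0 °C then closes the oxirane to 13.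

**Step 8.**
- Most likely failure: insufficient discrimination between the two secondary hydroxyls. This would lead to acylation at O2, to overacylation, or to O3-to-O2 benzoyl migration during work-up.
- Fallback (from 11, back at 13): O2 is masked by a template and steric bias is not relied on. Phenylboronic acid with azeotropic removal of water ties O7 and O2 (a 1,3-diol; the trans 2,3-diol cannot compete) into the cyclic phenylboronate F9. BzCl in pyridine acylates the only free hydroxyl and gives the boronate benzoate F10. Exchange with pinacol releases the 3-benzoate diol F11. One equivalent of BzCl with collidine at −78 °C then meets a primary and a hindered secondary hydroxyl and should give 13.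

## Further compounds

F1 | step 4 | (E)-7-chloro-6,7-dideoxy-2,3,4-tris-O-(triethylsilyl)-D-gluco-hept-6-enopyranose (lactol, anomers) | OC1[C@H](O[Si](CC)(CC)CC)[C@@H](O[Si](CC)(CC)CC)[C@H](O[Si](CC)(CC)CC)[C@@H](/C=C/Cl)O1
F2 | step 4 | (E)-1,5-anhydro-7-chloro-6,7-dideoxy-2,3,4-tris-O-(triethylsilyl)-D-arabino-hepta-1,6-dienitol (2-silyloxy glycal) | C1=C(O[Si](CC)(CC)CC)[C@@H](O[Si](CC)(CC)CC)[C@H](O[Si](CC)(CC)CC)[C@@H](/C=C/Cl)O1
F3 | step 4 | (1R,2S,5R,6S)-2-chloro-1,5,6-tris(triethylsilyloxy)cyclohex-3-ene-1-carbaldehyde | O=C[C@@]1(O[Si](CC)(CC)CC)[C@@H](Cl)C=C[C@@H](O[Si](CC)(CC)CC)[C@@H]1O[Si](CC)(CC)CC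
F4 | step 2 | 2,3,4-tris-O-(triethylsilyl)-D-glucono-1,5-lactone | O=C1[C@H](O[Si](CC)(CC)CC)[C@@H](O[Si](CC)(CC)CC)[C@H](O[Si](CC)(CC)CC)[C@@H](CO)O1
F5 | step 3 | (E)-6,7-dideoxy-7-(tributylstannyl)-2,3,4-tris-O-(triethylsilyl)-D-gluco-hept-6-enono-1,5-lactone | O=C1[C@H](O[Si](CC)(CC)CC)[C@@H](O[Si](CC)(CC)CC)[C@H](O[Si](CC)(CC)CC)[C@@H](/C=C/[Sn](CCCC)(CCCC)CCCC)O1
F6 | step 7 | [(1S,2S,5R,6S)-2-chloro-1,5,6-tris(triethylsilyloxy)cyclohex-3-en-1-yl]methyl benzoate | O=C(OC[C@@]1(O[Si](CC)(CC)CC)[C@@H](Cl)C=C[C@@H](O[Si](CC)(CC)CC)[C@@H]1O[Si](CC)(CC)CC)c1ccccc1
F7 | step 7 | [(1S,2S,5R,6S)-2-chloro-1,5,6-trihydroxycyclohex-3-en-1-yl]methyl benzoate | O=C(OC[C@@]1(O)[C@@H](Cl)C=C[C@@H](O)[C@@H]1O)c1ccccc1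
F8 | step 7 | [(1S,2S,5R,6S)-5-(benzoyloxy)-2-chloro-1,6-dihydroxycyclohex-3-en-1-yl]methyl benzoate | O=C(OC[C@@]1(O)[C@@H](Cl)C=C[C@@H](OC(=O)c2ccccc2)[C@@H]1O)c1ccccc1
F9 | step 8 | cyclic O2,O7-phenylboronate of 11 (free 3-OH) | B1(c2ccccc2)OC[C@@]23O[C@@H]2C=C[C@@H](O)[C@@H]3O1
F10 | step 8 | cyclic O2,O7-phenylboronate of 11, 3-benzoate | B1(c2ccccc2)OC[C@@]23O[C@@H]2C=C[C@@H](OC(=O)c2ccccc2)[C@@H]3O1
F11 | step 8 | (1S,2S,3R,6R)-2-hydroxy-1-(hydroxymethyl)-7-oxabicyclo[4.1.0]hept-4-en-3-yl benzoate | OC[C@@]12O[C@@H]1C=C[C@@H](OC(=O)c1ccccc1)[C@@H]2O
A1 | alternative 1 | [(5R,6R)-5-(benzoyloxy)-6-hydroxycyclohexa-1,3-dien-1-yl]methyl benzoate | O=C(OCC1=CC=C[C@@H](OC(=O)c2ccccc2)[C@@H]1O)c1ccccc1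
A2 | alternative 2 | 1,4-endoperoxide of A1 (2,3-dioxabicyclo[2.2.2]oct-5-ene; peroxide bridge C1–O–O–C4 cis to C2–OH, trans to C3–OBz) | O=C(OC[C@@]12OO[C@@H](C=C1)[C@@H](OC(=O)c1ccccc1)[C@@H]2O)c1ccccc1
A3 | alternative 3 | 1-[(2Z,4R,5S)-7-(benzoyloxy)-4,5-bis(tert-butyldimethylsilyloxy)-6-oxohept-2-en-1-yl]thiolan-1-ium bromide | O=C(OCC(=O)[C@@H](O[Si](C)(C)C(C)(C)C)[C@H](O[Si](C)(C)C(C)(C)C)/C=C\C[S+]1CCCC1)c1ccccc1.[Br-]
A4 | alternative 3 | [(1R,2S,3R,6R)-2,3-bis(tert-butyldimethylsilyloxy)-7-oxabicyclo[4.1.0]hept-4-en-1-yl]methyl benzoate | O=C(OC[C@@]12O[C@@H]1C=C[C@@H](O[Si](C)(C)C(C)(C)C)[C@@H]2O[Si](C)(C)C(C)(C)C)c1ccccc1
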